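**Retrosynthetic overview**

1. Target 18 ⇐ intramolecular Diels–Alder reaction of the cis-bicyclo[4.2.0]octa-2,4-diene 17 (dienoate arm as 4π partner, nearer ring-A double bond as 2π partner). This closes the cyclopentane (ring C) and the ester-bearing cyclohexene (ring D) together and sets their four stereocentres. 17 is made in the same flask by dehydration of alcohol 16.
2. 16 ⇐ C4-phosphonate olefination, one-carbon homologation and Shapiro olefination of photoadduct 9. The tether oxygen ends as the hydroxyl that is lost when its carbon becomes sp2.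
3. 9 ⇐ intramolecular enone–alkene [2+2] photocycloaddition of the acetal-tethered enone 8. The cyclobutane (ring B) closes by the bond between the chain-bearing carbon and the carbon α to the ketone (the allylic ring-fusion CH of ring A in 18); a temporary tetrahydrofuran acetal ring forms in the same event.
4. 8 ⇐ (R)-4-hydroxycyclohex-2-enone 7 (ring A and the only stereocentre brought in) + enal acetal 6 (from 1,7-dibromoheptane, (E)-propenylboronic acid and propynal diethyl acetal). Ring order: A (bought) → B plus temporary acetal ring (step 5) → C and D (step 11).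
5. Enabling feature: ring B shares an edge with ring A, and the ring-A carbon next to that edge (the CH common to rings A, C and D in 18) is a trigonal CH of the cyclohexadiene in 17. An oxygen on that carbon can therefore hold the alkene three atoms from the enone β-carbon (rule of five) and later vanish by elimination.

Key step: step 5

Remark: (R)-4-hydroxycyclohex-2-en-1-one (7) is taken as a purchasable chiral building block; its carbinol carbon is the only stereocentre introduced from outside.

**Route**

Step 1
Reactants: 1 1,7-dibromoheptane; 2 (E)-prop-1-en-1-ylboronic acid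
Product: 3 (E)-10-bromodec-2-ene
Conditions: Pd(OAc)2 (cat.), P(t-Bu)2Me (cat.), KOt-Bu, tert-amyl alcohol, rt; 1 in threefold excess
Reagents that add atoms: none
Why: Alkyl–alkenyl Suzuki–Miyaura coupling of a primary alkyl bromide; the E geometry of the boronic acid is retained and the excess of 1 should limit double coupling.

Step 2
Reactants: 4 3,3-diethoxyprop-1-yne; 3 (E)-10-bromodec-2-ene
Product: 5 (E)-13,13-diethoxytridec-2-en-11-yne
Conditions: n-BuLi, THF, −78 °C; then 3, DMPU, −78 °C → rt
Reagents that add atoms: none
Why: SN2 alkylation of the lithium acetylide of 4 by the primary bromide; the isolated alkene and the acetal are inert.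

Step 3
Reactants: 5 (E)-13,13-diethoxytridec-2-en-11-yne
Product: 6 (2Z,11E)-1,1-diethoxytrideca-2,11-diene
Conditions: H2 (1 atm), Pd/CaCO3 poisoned with Pb(OAc)2 (Lindlar catalyst), quinoline, hexane, rt
Reagents that add atoms: none
Why: Lindlar semihydrogenation delivers hydrogen syn and stops at the Z-alkene without touching the isolated E-alkene; the geometry made here is erased in step 5.

Step 4
Reactants: 7 (R)-4-hydroxycyclohex-2-en-1-one; 6 (2Z,11E)-1,1-diethoxytrideca-2,11-diene
Product: 8 (4R)-4-{[(2Z,11E)-1-ethoxytrideca-2,11-dien-1-yl]oxy}cyclohex-2-en-1-one (both epimers at the acetal carbon)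
Conditions: PPTS (cat.), PhMe, 5 Å MS, 40 °C; 6 in excess
Reagents that add atoms: none
Why: Acid-catalysed transacetalisation through an allyl-stabilised oxocarbenium ion exchanges one ethoxy group for the secondary hydroxyl of 7 without touching its stereocentre; the acetal-carbon epimers converge in step 9.

Step 5
Reactants: 8 (4R)-4-{[(2Z,11E)-1-ethoxytrideca-2,11-dien-1-yl]oxy}cyclohex-2-en-1-one
Product: 9 tricyclic keto acetal: cyclohexanone with a cis-fused cyclobutane on its C2–C3 bond and a cis-fused 2-ethoxytetrahydrofuran on its C3–C4 bond (ring oxygen on C4; acetal carbon on the cyclobutane); (E)-dec-8-enyl chain exo on the fourth cyclobutane carbon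
Conditions: hν (366 nm), degassed MeCN (0.01 M), −20 °C → rt; then filtration through basic Al2O3
Reagents that add atoms: none
Why: Excitation of the enone (n→π*) and intersystem crossing give the triplet, whose β-carbon attacks the proximal carbon of the tethered alkene 5-exo, closing the temporary tetrahydrofuran acetal ring and leaving a triplet 1,4-biradical (α-keto radical and secondary alkyl radical); after spin inversion the biradical collapses and closes the cyclobutane by the bond between the α-carbon and the chain-bearing carbon. The closest known reaction type is the intramolecular enone–alkene [2+2] photocycloaddition of 4-(allyloxy)cycloalkenones, a 2-oxa-1,6-diene that follows the rule of five. The three-atom tether can reach only the enone face that carries the C–O bond of the carbinol centre from 7, which fixes the β-carbon and, through the cis-fused five-membered ring, the proximal alkene carbon. The α-carbon is set by closure on the same face (cis-bicyclo[4.2.0]octanone; any trans-fused material is epimerised on basic Al2O3), and the chain-bearing carbon by the freely rotating radical, which should place the decenyl chain on the convex face, so the alkene geometry of 8 does not matter. The step needs straight over crossed regiochemistry (secured by the 1,6-diene spacing), face selectivity (secured by the tether) and exo selectivity (sterics of the biradical closure); the isolated E-alkene and the acetal do not absorb at 366 nm.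

Step 6
Reactants: 9 tricyclic keto acetal
Product: 10 2,4,6-triisopropylbenzenesulfonyl hydrazone of 9
Conditions: 2,4,6-triisopropylbenzenesulfonyl hydrazide, THF, 4 Å MS, rt
Reagents that add atoms: 2,4,6-triisopropylbenzenesulfonyl hydrazide, CC(C)c1cc(C(C)C)c(S(=O)(=O)NN)c(C(C)C)c1
Why: Condensation of the ketone with the sulfonyl hydrazide gives the hydrazone needed for the Shapiro reaction; no acid is added, so the acetal survives.

Step 7
Reactants: 10 sulfonyl hydrazone of 9
Product: 11 tricyclic alkene acetal (as 9, with a C=C between the former carbonyl carbon and its CH2 neighbour)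
Conditions: n-BuLi (2.2 equiv), THF/TMEDA, −78 → 0 °C; then H2O
Reagents that add atoms: none
Why: Shapiro reaction: the dianion forms at the less substituted α-CH2, loses sulfinate and N2, and the vinyllithium is protonated, which places the ring-A double bond away from the cyclobutane and leaves all stereocentres untouched.

Step 8
Reactants: 11 tricyclic alkene acetal
Product: 12 five-membered lactol (2-hydroxytetrahydrofuran) corresponding to 11, both anomers
Conditions: AcOH/THF/H2O, 40 °C
Reagents that add atoms: water, O
Why: Mild aqueous acid hydrolyses the cyclic ethyl acetal to the lactol, which keeps the cyclobutane carbaldehyde masked and its α-stereocentre locked in the cis-fused ring.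

Step 9
Reactants: 12 five-membered lactol
Product: 14 six-membered lactol (2-hydroxytetrahydropyran fused to ring A and ring B; both anomers), via hydroxy enol ether 13 (not isolated)
Conditions: Ph3P(CH2OMe)Cl, KHMDS, THF, 0 °C → rt; then 1 M HCl, THF, rt
Reagents that add atoms: (methoxymethyl)triphenylphosphonium chloride, COC[P+](c1ccccc1)(c1ccccc1)c1ccccc1.[Cl-]; water, O
Why: Wittig methoxymethylenation of the lactol through its hydroxy aldehyde form, followed by acid hydrolysis of the enol ether, gives the one-carbon-homologated aldehyde, which closes on the neighbouring hydroxyl; no stereocentre other than the anomeric carbon is formed.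

Step 10
Reactants: 14 six-membered lactol; 15 methyl (E)-4-(diethoxyphosphoryl)but-2-enoate
Product: 16 methyl (2E,4E)-6-{5-hydroxy-8-[(E)-dec-8-en-1-yl]-cis-bicyclo[4.2.0]oct-2-en-7-yl}hexa-2,4-dienoate (C7 arm endo and cis to the C5 hydroxyl; C8 chain exo)
Conditions: LiHMDS, THF, −78 → 0 °C
Reagents that add atoms: none
Why: Horner–Wadsworth–Emmons olefination of the lactol in its open hydroxy aldehyde form with the lithiated vinylogous phosphonate should give the (2E,4E)-dienoate; the stereocentres are not involved.

Step 11
Reactants: 16 hydroxy dienoate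
Product: 18 target CNP0133550.1, via bicyclooctadiene dienoate 17 (not isolated)
Conditions: Burgess reagent, PhMe, 50 °C; then 100 °C
Reagents that add atoms: none
Why: Burgess dehydration is a syn elimination, and since the only syn β-hydrogen sits on the allylic CH2 the new double bond completes the ring-A 1,3-diene; the endo dienoate arm then adds as 4π partner to the nearer ring double bond in an intramolecular Diels–Alder reaction (the mode by which the endiandric acid B/C skeleton forms), the three-atom link through ring B fixing the face and the exo geometry that set the four stereocentres of rings C and D.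

**Compound list**

1 | 1,7-dibromoheptane | BrCCCCCCCBr | starting material
2 | (E)-prop-1-en-1-ylboronic acid | C/C=C/B(O)O | starting material
3 | (E)-10-bromodec-2-ene | C/C=C/CCCCCCCBr | intermediate
4 | 3,3-diethoxyprop-1-yne | C#CC(OCC)OCC | starting material
5 | (E)-13,13-diethoxytridec-2-en-11-yne | CCOC(OCC)C#CCCCCCCC/C=C/C | intermediate
6 | (2Z,11E)-1,1-diethoxytrideca-2,11-diene | CCOC(OCC)/C=C\CCCCCCC/C=C/C | intermediate
7 | (R)-4-hydroxycyclohex-2-en-1-one | O=C1C=C[C@H](O)CC1 | starting material
8 | (4R)-4-{[(2Z,11E)-1-ethoxytrideca-2,11-dien-1-yl]oxy}cyclohex-2-en-1-one, acetal epimers | O=C1C=C[C@H](OC(OCC)/C=C\CCCCCCC/C=C/C)CC1 | intermediate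
9 | tricyclic keto acetal (cyclohexanone cis-fused to cyclobutane and to 2-ethoxytetrahydrofuran; decenyl chain exo; acetal epimers) | C/C=C/CCCCCCC[C@@H]1[C@H]2C(=O)CC[C@H]3OC(OCC)[C@@H]1[C@@H]23 | intermediate
10 | 2,4,6-triisopropylbenzenesulfonyl hydrazone of 9 | C/C=C/CCCCCCC[C@@H]1[C@H]2C(=NNS(=O)(=O)c4c(C(C)C)cc(C(C)C)cc4C(C)C)CC[C@H]3OC(OCC)[C@@H]1[C@@H]23 | intermediate
11 | tricyclic alkene acetal | C/C=C/CCCCCCC[C@@H]1[C@H]2C=CC[C@H]3OC(OCC)[C@@H]1[C@@H]23 | intermediate
12 | five-membered lactol, anomers | C/C=C/CCCCCCC[C@@H]1[C@H]2C=CC[C@H]3OC(O)[C@@H]1[C@@H]23 | intermediate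
13 | hydroxy enol ether: 8-[(E)-dec-8-enyl]-7-(2-methoxyethenyl)-cis-bicyclo[4.2.0]oct-2-en-5-ol (7-endo, 8-exo; enol ether E/Z) | C/C=C/CCCCCCC[C@@H]1[C@H]2C=CC[C@@H](O)[C@H]2[C@H]1C=COC | intermediate
14 | six-membered lactol, anomers | C/C=C/CCCCCCC[C@@H]1[C@H]2C=CC[C@H]3OC(O)C[C@@H]1[C@@H]23 | intermediate
15 | methyl (E)-4-(diethoxyphosphoryl)but-2-enoate | CCOP(=O)(OCC)C/C=C/C(=O)OC | starting material
16 | methyl (2E,4E)-6-{5-hydroxy-8-[(E)-dec-8-en-1-yl]-cis-bicyclo[4.2.0]oct-2-en-7-yl}hexa-2,4-dienoate (7-endo, 8-exo) | C/C=C/CCCCCCC[C@@H]1[C@H]2C=CC[C@@H](O)[C@H]2[C@H]1C/C=C/C=C/C(=O)OC | intermediate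
17 | methyl (2E,4E)-6-{8-[(E)-dec-8-en-1-yl]-cis-bicyclo[4.2.0]octa-2,4-dien-7-yl}hexa-2,4-dienoate (7-endo, 8-exo) | C/C=C/CCCCCCC[C@@H]1[C@H]2C=CC=C[C@H]2[C@H]1C/C=C/C=C/C(=O)OC | intermediate
18 | CNP0133550.1 (tetracyclic methyl ester) | C/C=C/CCCCCCC[C@@H]1[C@H]2C=C[C@@H]3[C@@H]4[C@H]2[C@H]1C[C@H]4C=C[C@H]3C(=O)OC | target

**Totals**

Total step count: 11. Longest linear sequence: 11 steps (1 → 3 → 5 → 6 → 8 → 9 → 10 → 11 → 12 → 14 → 16 → 18).

**Steps most likely to fail**

Step 5 (key photocycloaddition). What may go wrong: the triplet biradical may revert to the alkene instead of closing, so that only Z/E isomerisation is seen, or closure may be poorly exo-selective at the chain-bearing carbon. Fallback, a copper-templated ground-state route: from 8, 1,2-reduction (NaBH4, CeCl3·7H2O, MeOH, −78 °C) gives the allylic alcohol (4R)-4-{[(2Z,11E)-1-ethoxytrideca-2,11-dien-1-yl]oxy}cyclohex-2-en-1-ol F1. Irradiation at 254 nm with catalytic (CuOTf)2·C6H6 in Et2O, where monovalent copper binds both double bonds of the diallyl-ether unit and alkene geometry is scrambled on the metal, should close the same two rings to the tricyclic cyclobutane alcohol F2. Oxidation with Dess–Martin periodinane returns to the route at 9.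

Step 4 (mixed acetal). What may go wrong: loss of ethanol from the oxocarbenium ion to a dienol ether, double exchange to the symmetrical acetal, or acid-induced dehydration of 7. Fallback, a neutral palladium-catalysed hydroalkoxylation of an alkoxyallene: from 3, alkylation of lithiated ethyl propargyl ether (n-BuLi, THF/DMPU) gives (E)-13-ethoxytridec-2-en-11-yne F3. KOt-Bu (THF, 0 °C) isomerises it to (11E)-1-ethoxytrideca-1,2,11-triene F4. Addition of 7 across the allene (Pd(OAc)2, dppp, Et3N, MeCN) gives the 2E isomer of 8 F5, which is irradiated as in step 5 and comes back to the route at 9.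

Step 10 (olefination on the lactol). What may go wrong: conjugate re-addition of the liberated alkoxide to the new dienoate, or sluggish opening of the lactol. Fallback, dehydration before olefination: from 14, 1,3-propanedithiol and BF3·OEt2 (CH2Cl2, −20 °C) open the lactol to the hydroxy dithiane F6. Burgess dehydration (PhMe, 50 °C) gives the bicyclooctadiene dithiane F7. MeI and CaCO3 in aqueous MeCN unmask the dienal F8. Olefination of F8 with 15 (LiHMDS, THF, −78 °C) rejoins the route at 17, which is heated on to 18.

Further compounds
F1 | step 5 | (4R)-4-{[(2Z,11E)-1-ethoxytrideca-2,11-dien-1-yl]oxy}cyclohex-2-en-1-ol | OC1C=C[C@H](OC(OCC)/C=C\CCCCCCC/C=C/C)CC1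
F2 | step 5 | tricyclic cyclobutane alcohol (9 with CH–OH in place of C=O) | C/C=C/CCCCCCC[C@@H]1[C@H]2C(O)CC[C@H]3OC(OCC)[C@@H]1[C@@H]23
F3 | step 4 | (E)-13-ethoxytridec-2-en-11-yne | CCOCC#CCCCCCCC/C=C/C
F4 | step 4 | (11E)-1-ethoxytrideca-1,2,11-triene | CCOC=C=CCCCCCCC/C=C/C
F5 | step 4 | (4R)-4-{[(2E,11E)-1-ethoxytrideca-2,11-dien-1-yl]oxy}cyclohex-2-en-1-one | O=C1C=C[C@H](OC(OCC)/C=C/CCCCCCC/C=C/C)CC1
F6 | step 10 | 8-[(E)-dec-8-enyl]-7-(1,3-dithian-2-ylmethyl)-cis-bicyclo[4.2.0]oct-2-en-5-ol | C/C=C/CCCCCCC[C@@H]1[C@H]2C=CC[C@@H](O)[C@H]2[C@H]1CC3SCCCS3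
F7 | step 10 | 2-({8-[(E)-dec-8-enyl]-cis-bicyclo[4.2.0]octa-2,4-dien-7-yl}methyl)-1,3-dithiane | C/C=C/CCCCCCC[C@@H]1[C@H]2C=CC=C[C@H]2[C@H]1CC3SCCCS3
F8 | step 10 | 2-{8-[(E)-dec-8-enyl]-cis-bicyclo[4.2.0]octa-2,4-dien-7-yl}acetaldehyde | C/C=C/CCCCCCC[C@@H]1[C@H]2C=CC=C[C@H]2[C@H]1CC=O
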